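**Retrosynthetic overview**
- The last step is removal of the aryl silyl ether from the O‑TBS flavanone.
- Rings C and A come from one acyclic δ‑hydroxy‑β‑diketo‑dioxinone in one pot: ring C first (acid cyclodehydration, O1–C8a), then ring A (thermal acylketene C‑acylation, C4a–C5). C2 and the prenyl position are already fixed in the chain.
- The chain comes from a crossed Claisen condensation of a prenylated keto‑dioxinone dianion with an (S)‑β‑hydroxy ester.
- The (S)‑β‑hydroxy ester comes from a catalytic asymmetric acetate aldol on TBS‑vanillin, which sets C2.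
- The keto‑dioxinone comes from the diketene–acetone adduct by γ‑prenylation, then γ‑acetylation.

Assumption: the target is read as the (2S)‑flavanone. LDA, LiHMDS and the Denmark bis‑phosphoramide are bought, and the catalyst antipode used is the one that gives Si‑face attack (sense not assigned here; confirm on the first batch by chiral HPLC).

**Step 1**
Reactants: 1 vanillin
Product: 2 4‑(tert‑butyldimethylsilyloxy)‑3‑methoxybenzaldehyde
Conditions: TBSCl (1.1 equiv), imidazole (2.2 equiv), CH2Cl2, 0 °C → rt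
Reagents that add atoms: tert‑butyldimethylsilyl chloride, CC(C)(C)[Si](C)(C)Cl
Why: Standard phenol silylation (Corey protocol); the silyl ether keeps the aldehyde electrophilic and later prevents p‑quinone‑methide ionisation of the benzylic alcohol.

**Step 2**
Reactants: 2 4‑(tert‑butyldimethylsilyloxy)‑3‑methoxybenzaldehyde; 3 1‑(tert‑butyldimethylsilyloxy)‑1‑methoxyethene
Product: 5 methyl (3S)‑3‑[4‑(tert‑butyldimethylsilyloxy)‑3‑methoxyphenyl]‑3‑hydroxypropanoate, via trichlorosilyl aldolate 4 (not isolated)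
Conditions: SiCl4 (1.1 equiv), Denmark bis‑phosphoramide (5 mol %, antipode for Si‑face attack), CH2Cl2, –78 °C; cold sat. aq. NaHCO3
Reagents that add atoms: none
Why: Lewis‑base‑activated SiCl4 (chiral phosphoramide‑bound trichlorosilyl cation) binds the aldehyde and the acetate ketene acetal adds to its Si face (Denmark‑type catalytic asymmetric Mukaiyama aldol), which sets the only stereocenter as S.

**Step 3**
Reactants: 6 2,2,6‑trimethyl‑4H‑1,3‑dioxin‑4‑one; 7 prenyl bromide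
Product: 8 2,2‑dimethyl‑6‑(4‑methylpent‑3‑en‑1‑yl)‑4H‑1,3‑dioxin‑4‑one
Conditions: LDA (1.05 equiv), THF–DMPU (5:1), –78 °C; then 7, –78 → –30 °C
Reagents that add atoms: none
Why: Vinylogous (γ) alkylation of the lithium dienolate of the dioxinone, favoured by the polar co‑solvent, with SN2 attack at the primary carbon of the allylic bromide giving the linear prenyl chain.

**Step 4**
Reactants: 8 2,2‑dimethyl‑6‑(4‑methylpent‑3‑en‑1‑yl)‑4H‑1,3‑dioxin‑4‑one; 9 acetyl chloride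
Product: 10 2,2‑dimethyl‑6‑(6‑methyl‑2‑oxohept‑5‑en‑3‑yl)‑4H‑1,3‑dioxin‑4‑one
Conditions: 8 (2.0 equiv), LiHMDS (2.0 equiv), THF, –78 °C; 9 (1.0 equiv), –78 °C; AcOH quench (excess 8 recovered)
Reagents that add atoms: none
Why: γ‑C‑Acylation of the dioxinone dienolate (Barrett‑type crossed Claisen); the second equivalent of dienolate deprotonates the more acidic keto‑dioxinone and so stops over‑acylation.

**Step 5**
Reactants: 10 2,2‑dimethyl‑6‑(6‑methyl‑2‑oxohept‑5‑en‑3‑yl)‑4H‑1,3‑dioxin‑4‑one; 5 methyl (3S)‑3‑[4‑(tert‑butyldimethylsilyloxy)‑3‑methoxyphenyl]‑3‑hydroxypropanoate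
Product: 11 6‑[(10S)‑10‑[4‑(tert‑butyldimethylsilyloxy)‑3‑methoxyphenyl]‑10‑hydroxy‑2‑methyl‑6,8‑dioxodec‑2‑en‑5‑yl]‑2,2‑dimethyl‑4H‑1,3‑dioxin‑4‑one
Conditions: 10 (3.0 equiv), LDA (6.0 equiv), THF, –78 → –40 °C; 5 (1.0 equiv), –78 → –30 °C; AcOH, –78 °C; pH 6 work‑up, used at once
Reagents that add atoms: none
Why: Harris/Barrett crossed Claisen in which the terminal methyl carbanion of the keto‑dioxinone dianion attacks the ester; 5 reacts as its lithium alkoxide, which blocks β‑elimination (as in Claisen condensations of unprotected β‑hydroxy esters with excess enolate), and the stereocenter is not involved.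

**Step 6**
Reactants: 11 6‑[(10S)‑10‑[4‑(tert‑butyldimethylsilyloxy)‑3‑methoxyphenyl]‑10‑hydroxy‑2‑methyl‑6,8‑dioxodec‑2‑en‑5‑yl]‑2,2‑dimethyl‑4H‑1,3‑dioxin‑4‑one
Product: 14 (2S)‑2‑[4‑(tert‑butyldimethylsilyloxy)‑3‑methoxyphenyl]‑5,7‑dihydroxy‑8‑(3‑methylbut‑2‑en‑1‑yl)‑2,3‑dihydro‑4H‑chromen‑4‑one, via dihydropyranone dioxinone 12 (not isolated), via acylketene 13 (not isolated)
Conditions: PPTS (20 mol %), 4 Å MS, PhMe (0.01 M), 40 °C, 3 h; then 110 °C, 1 h
Reagents that add atoms: none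
Why: Proposed new method: mild acid closes the δ‑hydroxy‑β‑diketone to the 2,3‑dihydro‑4H‑pyran‑4‑one 12 (known cyclodehydration; the C2–O bond is untouched so S is kept, and the future C8a oxygen is tied up as the ring ether); heating then expels acetone from the dioxinone (retro‑[4+2]) to give acylketene 13, whose only six‑membered closure is C‑acylation of the pyranone enol‑ether carbon (6π‑electrocyclisation of the dienyl‑ketene tautomer, a vinylogous Claisen), and tautomerisation gives the phloroglucinol ring with prenyl fixed at C8; closest known chemistry is the biomimetic aromatisation of diketo‑dioxinones through acylketenes (Barrett), the electrocyclisation step of the Danheiser benzannulation and Harris‑type Claisen cyclisation of triketo esters.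

**Step 7**
Reactants: 14 (2S)‑2‑[4‑(tert‑butyldimethylsilyloxy)‑3‑methoxyphenyl]‑5,7‑dihydroxy‑8‑(3‑methylbut‑2‑en‑1‑yl)‑2,3‑dihydro‑4H‑chromen‑4‑one
Product: 15 (2S)‑5,7‑dihydroxy‑2‑(4‑hydroxy‑3‑methoxyphenyl)‑8‑(3‑methylbut‑2‑en‑1‑yl)‑2,3‑dihydro‑4H‑chromen‑4‑one
Conditions: KHF2 (2.5 equiv), MeOH, rt
Reagents that add atoms: none
Why: Bifluoride cleaves the aryl silyl ether under weakly acidic conditions (fluoride desilylation) that neither open the flavanone ring (no racemisation at C2) nor touch the prenyl alkene.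

**Compound list**
1 | vanillin | COc1cc(C=O)ccc1O | starting material
2 | 4‑(tert‑butyldimethylsilyloxy)‑3‑methoxybenzaldehyde | COc1cc(C=O)ccc1O[Si](C)(C)C(C)(C)C | intermediate
3 | 1‑(tert‑butyldimethylsilyloxy)‑1‑methoxyethene | COC(=C)O[Si](C)(C)C(C)(C)C | starting material
4 | methyl (3S)‑3‑[4‑(tert‑butyldimethylsilyloxy)‑3‑methoxyphenyl]‑3‑(trichlorosilyloxy)propanoate | COc1cc([C@@H](O[Si](Cl)(Cl)Cl)CC(=O)OC)ccc1O[Si](C)(C)C(C)(C)C | intermediate
5 | methyl (3S)‑3‑[4‑(tert‑butyldimethylsilyloxy)‑3‑methoxyphenyl]‑3‑hydroxypropanoate | COc1cc([C@@H](O)CC(=O)OC)ccc1O[Si](C)(C)C(C)(C)C | intermediate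
6 | 2,2,6‑trimethyl‑4H‑1,3‑dioxin‑4‑one | CC1=CC(=O)OC(C)(C)O1 | starting material
7 | prenyl bromide (1‑bromo‑3‑methylbut‑2‑ene) | CC(C)=CCBr | starting material
8 | 2,2‑dimethyl‑6‑(4‑methylpent‑3‑en‑1‑yl)‑4H‑1,3‑dioxin‑4‑one | CC(C)=CCCC1=CC(=O)OC(C)(C)O1 | intermediate
9 | acetyl chloride | CC(Cl)=O | starting material
10 | 2,2‑dimethyl‑6‑(6‑methyl‑2‑oxohept‑5‑en‑3‑yl)‑4H‑1,3‑dioxin‑4‑one (racemic, keto/enol) | CC(=O)C(CC=C(C)C)C1=CC(=O)OC(C)(C)O1 | intermediate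
11 | 6‑[(10S)‑10‑[4‑(tert‑butyldimethylsilyloxy)‑3‑methoxyphenyl]‑10‑hydroxy‑2‑methyl‑6,8‑dioxodec‑2‑en‑5‑yl]‑2,2‑dimethyl‑4H‑1,3‑dioxin‑4‑one (epimers at C5, tautomers) | COc1cc([C@@H](O)CC(=O)CC(=O)C(CC=C(C)C)C2=CC(=O)OC(C)(C)O2)ccc1O[Si](C)(C)C(C)(C)C | intermediate
12 | 6‑{1‑[(2S)‑2‑[4‑(tert‑butyldimethylsilyloxy)‑3‑methoxyphenyl]‑4‑oxo‑3,4‑dihydro‑2H‑pyran‑6‑yl]‑4‑methylpent‑3‑en‑1‑yl}‑2,2‑dimethyl‑4H‑1,3‑dioxin‑4‑one | COc1cc([C@@H]2CC(=O)C=C(O2)C(CC=C(C)C)C2=CC(=O)OC(C)(C)O2)ccc1O[Si](C)(C)C(C)(C)C | intermediate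
13 | 4‑[(2S)‑2‑[4‑(tert‑butyldimethylsilyloxy)‑3‑methoxyphenyl]‑4‑oxo‑3,4‑dihydro‑2H‑pyran‑6‑yl]‑7‑methylocta‑1,6‑diene‑1,3‑dione (acylketene) | COc1cc([C@@H]2CC(=O)C=C(O2)C(CC=C(C)C)C(=O)C=C=O)ccc1O[Si](C)(C)C(C)(C)C | intermediate
14 | (2S)‑2‑[4‑(tert‑butyldimethylsilyloxy)‑3‑methoxyphenyl]‑5,7‑dihydroxy‑8‑(3‑methylbut‑2‑en‑1‑yl)‑2,3‑dihydro‑4H‑chromen‑4‑one | COc1cc([C@@H]2CC(=O)c3c(O)cc(O)c(CC=C(C)C)c3O2)ccc1O[Si](C)(C)C(C)(C)C | intermediate
15 | (2S)‑5,7‑dihydroxy‑2‑(4‑hydroxy‑3‑methoxyphenyl)‑8‑(3‑methylbut‑2‑en‑1‑yl)‑2,3‑dihydro‑4H‑chromen‑4‑one | COc1cc([C@@H]2CC(=O)c3c(O)cc(O)c(CC=C(C)C)c3O2)ccc1O | target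

**Step count and risks**
Total steps: 7. Longest linear sequence: 5 (steps 1, 2, 5, 6, 7; the branch 3, 4, 5, 6, 7 is equally long).

The three steps most likely to fail, in order:

The double ring closure (step 6) is the least certain. Before ring C has closed, 11 can aromatise in the aldol mode (to a resorcylate or dihydroisocoumarin) or, if heated too early, be trapped as a 4‑hydroxy‑2‑pyrone; the hot acidic stage could also erode ee. The fallback builds the two rings by cycloadditions instead; it sets out from 2 and 7 and comes back at 14. An asymmetric hetero‑Diels–Alder reaction of 2 with Danishefsky's diene (chiral Cr(III)–salen or Ti–BINOL catalyst, then TFA) gives (2S)‑2‑[4‑(tert‑butyldimethylsilyloxy)‑3‑methoxyphenyl]‑2,3‑dihydro‑4H‑pyran‑4‑one F1, and I2/pyridine converts it into the 5‑iodo derivative F2. In parallel, 7 alkylates the dianion of methyl acetoacetate (LDA, 2 equiv) to methyl 7‑methyl‑3‑oxooct‑6‑enoate F3, which is silylated (Et3N, TMSCl) to methyl 7‑methyl‑3‑(trimethylsilyloxy)octa‑2,6‑dienoate F4 and then (LDA, TMSCl) to 1‑methoxy‑7‑methyl‑1,3‑bis(trimethylsilyloxy)octa‑1,3,6‑triene F5. Thermal Diels–Alder addition of F5 to F2 (PhMe, 80–110 °C, solid NaHCO3) joins the prenyl‑bearing diene terminus to C6 and the ketene‑acetal carbon to C5 of the pyranone, as in Brassard additions to halo‑quinones; loss of HI, methanol and the silyl groups aromatises the adduct to 14.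

The crossed Claisen (step 5) may suffer from the hindered, doubly enolisable dianion of 10 and from the lability of 11. The fallback introduces the prenyl group after ring C is closed; it sets out from 6, 9 and 5 and comes back at 12, which is then only heated as in the second half of step 6. Acetylation of the dienolate of 6 with 9 (LiHMDS, –78 °C) gives 2,2‑dimethyl‑6‑(2‑oxopropyl)‑4H‑1,3‑dioxin‑4‑one F6, whose unhindered dianion (LDA) condenses with 5 to 6‑[(6S)‑6‑[4‑(tert‑butyldimethylsilyloxy)‑3‑methoxyphenyl]‑6‑hydroxy‑2,4‑dioxohexyl]‑2,2‑dimethyl‑4H‑1,3‑dioxin‑4‑one F7. PPTS closes it to 6‑{[(2S)‑2‑[4‑(tert‑butyldimethylsilyloxy)‑3‑methoxyphenyl]‑4‑oxo‑3,4‑dihydro‑2H‑pyran‑6‑yl]methyl}‑2,2‑dimethyl‑4H‑1,3‑dioxin‑4‑one F8. Its doubly vinylogous methylene, the most acidic C–H, is mono‑alkylated with 7 (Cs2CO3, DMF, 0 °C) to give 12.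

The γ‑prenylation (step 3) may give α‑alkylation or mixtures. The fallback builds the dioxinone ring after the prenyl group is in place; it sets out from 7 and comes back at 8. The dianion of tert‑butyl acetoacetate (LDA, 2 equiv) is alkylated at its γ‑carbon with 7 (Weiler alkylation) to tert‑butyl 7‑methyl‑3‑oxooct‑6‑enoate F9. Heating F9 with excess acetone in toluene (sealed, 120 °C) generates the acylketene, which is captured by acetone as 8.

**Further compounds**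
F1 | step 6 | (2S)‑2‑[4‑(tert‑butyldimethylsilyloxy)‑3‑methoxyphenyl]‑2,3‑dihydro‑4H‑pyran‑4‑one | COc1cc([C@@H]2CC(=O)C=CO2)ccc1O[Si](C)(C)C(C)(C)C
F2 | step 6 | (2S)‑2‑[4‑(tert‑butyldimethylsilyloxy)‑3‑methoxyphenyl]‑5‑iodo‑2,3‑dihydro‑4H‑pyran‑4‑one | COc1cc([C@@H]2CC(=O)C(I)=CO2)ccc1O[Si](C)(C)C(C)(C)C
F3 | step 6 | methyl 7‑methyl‑3‑oxooct‑6‑enoate | COC(=O)CC(=O)CCC=C(C)C
F4 | step 6 | methyl 7‑methyl‑3‑(trimethylsilyloxy)octa‑2,6‑dienoate | COC(=O)C=C(O[Si](C)(C)C)CCC=C(C)C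
F5 | step 6 | 1‑methoxy‑7‑methyl‑1,3‑bis(trimethylsilyloxy)octa‑1,3,6‑triene | COC(O[Si](C)(C)C)=CC(O[Si](C)(C)C)=CCC=C(C)C
F6 | step 5 | 2,2‑dimethyl‑6‑(2‑oxopropyl)‑4H‑1,3‑dioxin‑4‑one | CC(=O)CC1=CC(=O)OC(C)(C)O1
F7 | step 5 | 6‑[(6S)‑6‑[4‑(tert‑butyldimethylsilyloxy)‑3‑methoxyphenyl]‑6‑hydroxy‑2,4‑dioxohexyl]‑2,2‑dimethyl‑4H‑1,3‑dioxin‑4‑one | COc1cc([C@@H](O)CC(=O)CC(=O)CC2=CC(=O)OC(C)(C)O2)ccc1O[Si](C)(C)C(C)(C)C
F8 | step 5 | 6‑{[(2S)‑2‑[4‑(tert‑butyldimethylsilyloxy)‑3‑methoxyphenyl]‑4‑oxo‑3,4‑dihydro‑2H‑pyran‑6‑yl]methyl}‑2,2‑dimethyl‑4H‑1,3‑dioxin‑4‑one | COc1cc([C@@H]2CC(=O)C=C(O2)CC2=CC(=O)OC(C)(C)O2)ccc1O[Si](C)(C)C(C)(C)C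
F9 | step 3 | tert‑butyl 7‑methyl‑3‑oxooct‑6‑enoate | CC(C)=CCCC(=O)CC(=O)OC(C)(C)C
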